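**Retrosynthetic overview**

1. The target is a 5,5'-linked bichromone. Its carbonyl carbons C4 and C4' sit on C4a and C4a', each ortho to the C5–C5' bond. Joined to each other, C4 and C4' are C10 and C9 of a phenanthrene whose C4a–C4b bond is the biaryl axis.
2. Both pyranone rings are made last and together, by O1–C2 closure of o-hydroxyaryl β-amino enones. These come from a bis-ynone, and that from a biaryl-2,2'-dicarbaldehyde plus two 4-phenylbutynide units.
3. The dialdehyde comes from cleavage of the C9–C10 bond of 1,4,7,8-tetramethoxyphenanthrene (osmylation, then periodate).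
4. The phenanthrene comes from oxidative photocyclisation of (E)-1-(2,5-dimethoxyphenyl)-2-(2,3-dimethoxyphenyl)ethene. This forms the C5–C5' bond and the central ring. The stilbene is made by Horner–Wadsworth–Emmons olefination.
5. Ring order: central carbocycle (step 3, opened again in step 5), then the two pyranone rings (step 9).

Key step: step 3

Assumption 1: the target SMILES carries no stereodescriptor, so the hindered C5–C5' axis is not controlled and the product is taken as the racemate (or the freely rotating compound).
Assumption 2: 2,5-dimethoxybenzyl chloride is taken as a catalogue compound, which shortens the way to the stilbene to two steps.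

**Route**

Step 1
Reactants: 1 2,5-dimethoxybenzyl chloride
Product: 2 diethyl [(2,5-dimethoxyphenyl)methyl]phosphonate
Conditions: P(OEt)3 (neat, 1.5 equiv), 140 °C
Reagents that add atoms: triethyl phosphite, CCOP(OCC)OCC
Why: Michaelis–Arbuzov reaction, in which the phosphite displaces the activated benzylic chloride and the chloride then dealkylates the phosphonium ion, with volatile chloroethane leaving the melt.

Step 2
Reactants: 2 diethyl [(2,5-dimethoxyphenyl)methyl]phosphonate; 3 2,3-dimethoxybenzaldehyde
Product: 4 (E)-1-(2,5-dimethoxyphenyl)-2-(2,3-dimethoxyphenyl)ethene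
Conditions: KOtBu, THF, 0 °C to rt
Reagents that add atoms: none
Why: Horner–Wadsworth–Emmons olefination of a benzylic phosphonate with an aromatic aldehyde should give the E-stilbene through the reversibly formed anti adduct, and any Z isomer is harmless because light equilibrates the two in the next step.

Step 3
Reactants: 4 (E)-1-(2,5-dimethoxyphenyl)-2-(2,3-dimethoxyphenyl)ethene
Product: 7 1,4,7,8-tetramethoxyphenanthrene, via (Z)-stilbene 5 (not isolated), via trans-4a,4b-dihydrophenanthrene 6 (not isolated)
Conditions: hν (medium-pressure Hg lamp, Pyrex filter), I2 (1.1 equiv), methyloxirane (excess), degassed toluene (about 2 mM), Ar, rt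
Reagents that add atoms: none
Why: Light interconverts 4 and its Z isomer 5, and 5 undergoes a conrotatory six-electron electrocyclisation of the aryl–ethene–aryl hexatriene to the trans-4a,4b-dihydrophenanthrene 6, which iodine dehydrogenates irreversibly to 7 while methyloxirane consumes the HI (Mallory oxidative photocyclisation of a stilbene). The one ring formed is the central six-membered carbocycle, closed by 6π electrocyclisation between C6 of the 2,5-dimethoxyphenyl group and C6 of the 2,3-dimethoxyphenyl group, which is the future C5–C5' bond. No stereocentre remains, because the two trans hydrogens of 6 fixed by conrotation are removed in the oxidation. The step needs regioselective closure at the two ortho C–H carbons, and this is secured because each aryl group has only one ortho C–H, the other ortho carbon bearing methoxy; closure at a methoxy carbon gives a dihydrophenanthrene that iodine cannot aromatise and that reopens, and with HI scavenged its acid-promoted loss of methanol is not assisted. High dilution should suppress [2+2] dimerisation of the stilbene, and exclusion of oxygen protects the electron-rich phenanthrene.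

Step 4
Reactants: 7 1,4,7,8-tetramethoxyphenanthrene
Product: 9 cis-1,4,7,8-tetramethoxy-9,10-dihydrophenanthrene-9,10-diol (racemic), via bis(pyridine) osmate ester 8 (not isolated)
Conditions: OsO4 (1.1 equiv), pyridine, rt; then aq. KOH, D-mannitol, CH2Cl2
Reagents that add atoms: osmium tetroxide, O=[Os](=O)(=O)=O; pyridine, c1ccncc1, is held only in 8
Why: The C9–C10 bond is the most olefinic bond of a phenanthrene and undergoes suprafacial [3+2] osmylation, so both carbinol centres are set cis by syn addition through the cyclic osmate of hexavalent osmium, as the racemate because the two faces of planar 7 are enantiotopic.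

Step 5
Reactants: 9 cis-1,4,7,8-tetramethoxy-9,10-dihydrophenanthrene-9,10-diol
Product: 10 3,3',4',6-tetramethoxy-[1,1'-biphenyl]-2,2'-dicarbaldehyde
Conditions: NaIO4, THF/H2O, 0 °C to rt
Reagents that add atoms: none
Why: Malaprade glycol cleavage through a cyclic periodate ester, for which a cis-1,2-diol is the ideal substrate, opens the central ring to the biaryl dialdehyde without touching the aryl ethers.

Step 6
Reactants: 10 3,3',4',6-tetramethoxy-[1,1'-biphenyl]-2,2'-dicarbaldehyde; 11 4-phenylbut-1-yne
Product: 12 1,1'-(3,3',4',6-tetramethoxy-[1,1'-biphenyl]-2,2'-diyl)bis(5-phenylpent-2-yn-1-ol) (mixture of diastereomers)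
Conditions: 11 (3 equiv), n-BuLi, THF, −78 °C; then 10, −78 to 0 °C; aq. NH4Cl
Reagents that add atoms: none
Why: Twofold 1,2-addition of a lithium acetylide to aromatic aldehydes, run with excess acetylide to pull any lactolate of the mono-adduct through to the diol; the two carbinol centres are not controlled and need not be, since both are oxidised in step 7.

Step 7
Reactants: 12 1,1'-(3,3',4',6-tetramethoxy-[1,1'-biphenyl]-2,2'-diyl)bis(5-phenylpent-2-yn-1-ol)
Product: 13 1,1'-(3,3',4',6-tetramethoxy-[1,1'-biphenyl]-2,2'-diyl)bis(5-phenylpent-2-yn-1-one)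
Conditions: Dess–Martin periodinane (2.5 equiv), CH2Cl2, rt
Reagents that add atoms: none
Why: Dess–Martin oxidation of benzylic, propargylic secondary alcohols gives aryl ynones under neutral conditions without alkyne-to-allene isomerisation, and all diastereomers of 12 converge on one compound.

Step 8
Reactants: 13 1,1'-(3,3',4',6-tetramethoxy-[1,1'-biphenyl]-2,2'-diyl)bis(5-phenylpent-2-yn-1-one)
Product: 14 (2E,2'E)-1,1'-(3,3',4',6-tetramethoxy-[1,1'-biphenyl]-2,2'-diyl)bis[3-(diethylamino)-5-phenylpent-2-en-1-one]
Conditions: Et2NH (excess), EtOH, rt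
Reagents that add atoms: diethylamine, CCNCC
Why: Aza-Michael addition of a secondary amine to an ynone gives the β-amino enone (vinylogous amide), which marks the future C2 as the only electrophilic carbon so that the later O-cyclisation must be six-membered and cannot give an aurone.

Step 9
Reactants: 14 (2E,2'E)-1,1'-(3,3',4',6-tetramethoxy-[1,1'-biphenyl]-2,2'-diyl)bis[3-(diethylamino)-5-phenylpent-2-en-1-one]
Product: 16 6,8'-dihydroxy-2,2'-bis(2-phenylethyl)-4H,4'H-[5,5'-bichromene]-4,4'-dione (target), via tetrahydroxy bis-enaminone 15 (not isolated)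
Conditions: BBr3 (10 equiv), CH2Cl2, −78 °C to rt; H2O; then 2 M aq. HCl, EtOH, 60 °C, Ar
Reagents that add atoms: none
Why: BBr3 cleaves all four aryl methyl ethers (boron-assisted SN2 by bromide, the carbonyl-flanked ones first by chelation), and in acid each o-hydroxyaryl β-amino enone closes by 6-endo-trig oxa-Michael addition and loss of diethylamine to the 4-pyranone, a known chromone cyclisation that a partly hydrolysed 1,3-diketone would undergo as well.

**Compound list**

1 | 2,5-dimethoxybenzyl chloride | COc1ccc(OC)c(CCl)c1 | starting material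
2 | diethyl [(2,5-dimethoxyphenyl)methyl]phosphonate | CCOP(=O)(Cc1cc(OC)ccc1OC)OCC | intermediate
3 | 2,3-dimethoxybenzaldehyde | COc1cccc(C=O)c1OC | starting material
4 | (E)-1-(2,5-dimethoxyphenyl)-2-(2,3-dimethoxyphenyl)ethene | COc1ccc(OC)c(/C=C/c2cccc(OC)c2OC)c1 | intermediate
5 | (Z)-1-(2,5-dimethoxyphenyl)-2-(2,3-dimethoxyphenyl)ethene | COc1ccc(OC)c(/C=C\c2cccc(OC)c2OC)c1 | intermediate
6 | trans-1,4,7,8-tetramethoxy-4a,4b-dihydrophenanthrene (racemic) | COC1=CC=C(OC)[C@@H]2C1=CC=C1C(OC)=C(OC)C=C[C@H]12 | intermediate
7 | 1,4,7,8-tetramethoxyphenanthrene | COc1ccc(OC)c2c1ccc1c(OC)c(OC)ccc12 | intermediate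
8 | cyclic osmate ester of 7 at C9/C10, OsO2(OR)2(pyridine)2, cis (racemic) | COc1ccc(OC)c2c1[C@H]1O[Os-2](=O)(=O)([n+]3ccccc3)([n+]3ccccc3)O[C@H]1c1c(OC)c(OC)ccc12 | intermediate
9 | cis-(9R*,10S*)-1,4,7,8-tetramethoxy-9,10-dihydrophenanthrene-9,10-diol (racemic) | COc1ccc(OC)c2c1[C@@H](O)[C@@H](O)c1c(OC)c(OC)ccc12 | intermediate
10 | 3,3',4',6-tetramethoxy-[1,1'-biphenyl]-2,2'-dicarbaldehyde | COc1ccc(OC)c(-c2ccc(OC)c(OC)c2C=O)c1C=O | intermediate
11 | 4-phenylbut-1-yne | C#CCCc1ccccc1 | starting material
12 | 1,1'-(3,3',4',6-tetramethoxy-[1,1'-biphenyl]-2,2'-diyl)bis(5-phenylpent-2-yn-1-ol), diastereomer mixture | COc1ccc(OC)c(-c2ccc(OC)c(OC)c2C(O)C#CCCc2ccccc2)c1C(O)C#CCCc1ccccc1 | intermediate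
13 | 1,1'-(3,3',4',6-tetramethoxy-[1,1'-biphenyl]-2,2'-diyl)bis(5-phenylpent-2-yn-1-one) | COc1ccc(OC)c(-c2ccc(OC)c(OC)c2C(=O)C#CCCc2ccccc2)c1C(=O)C#CCCc1ccccc1 | intermediate
14 | (2E,2'E)-1,1'-(3,3',4',6-tetramethoxy-[1,1'-biphenyl]-2,2'-diyl)bis[3-(diethylamino)-5-phenylpent-2-en-1-one] | COc1ccc(OC)c(-c2ccc(OC)c(OC)c2C(=O)/C=C(/N(CC)CC)CCc2ccccc2)c1C(=O)/C=C(/N(CC)CC)CCc1ccccc1 | intermediate
15 | (2E,2'E)-1,1'-(3,3',4',6-tetrahydroxy-[1,1'-biphenyl]-2,2'-diyl)bis[3-(diethylamino)-5-phenylpent-2-en-1-one] | Oc1ccc(O)c(-c2ccc(O)c(O)c2C(=O)/C=C(/N(CC)CC)CCc2ccccc2)c1C(=O)/C=C(/N(CC)CC)CCc1ccccc1 | intermediate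
16 | 6,8'-dihydroxy-2,2'-bis(2-phenylethyl)-4H,4'H-[5,5'-bichromene]-4,4'-dione | O=c1cc(CCc2ccccc2)oc2ccc(O)c(-c3ccc(O)c4oc(CCc5ccccc5)cc(=O)c34)c12 | target

**Step count and risks**

Total step count: 9. Longest linear sequence: 9 steps (1 to 16).

Steps most likely to fail:

Step 3. The electrocyclisation has to form a bond next to the C5 methoxy group of the 2,5-dimethoxyphenyl ring and place that group in the bay region. If this closure is slow, closure at a methoxy-bearing carbon with loss of methanol, [2+2] dimerisation and photo-oxidation of the product can take over.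

Step 9. Cleavage of four methyl ethers in the presence of two vinylogous amides may stop early. The free hydroquinone and catechol rings of the open intermediate may also be oxidised before the pyranone rings close. The fallback closes the rings while the oxygens are still methylated and deprotects last. It sets out from 13: ICl in CH2Cl2 at −78 °C should effect demethylative 6-endo iodocyclisation of both o-methoxyaryl ynones to 3,3'-diiodo-6,8'-dimethoxy-2,2'-bis(2-phenylethyl)-4H,4'H-[5,5'-bichromene]-4,4'-dione F1. Palladium-catalysed hydrodeiodination (Pd(OAc)2, PPh3, HCO2Na, DMF, 80 °C) gives 6,8'-dimethoxy-2,2'-bis(2-phenylethyl)-4H,4'H-[5,5'-bichromene]-4,4'-dione F2. BBr3 in CH2Cl2 then removes the two remaining methyl groups from the robust chromone and comes back to the route at 16.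

Step 6. After the first addition the alkoxide can add to the neighbouring aldehyde across the biaryl and hold it as a seven-membered lactolate, so the reaction may stall at the mono-adduct. The fallback avoids alkoxide intermediates and goes through the acid oxidation level. It sets out from 10: Pinnick oxidation (NaClO2, NaH2PO4, 2-methylbut-2-ene, t-BuOH/H2O) gives 3,3',4',6-tetramethoxy-[1,1'-biphenyl]-2,2'-dicarboxylic acid F3. Oxalyl chloride with catalytic DMF in CH2Cl2 gives 3,3',4',6-tetramethoxy-[1,1'-biphenyl]-2,2'-dicarbonyl dichloride F4. Twofold acyl Sonogashira coupling with 11 (PdCl2(PPh3)2, CuI, Et3N, THF, rt) forms both ynones directly and comes back to the route at 13, so that step 7 is not needed.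

**Further compounds**

F1 | step 9 | 3,3'-diiodo-6,8'-dimethoxy-2,2'-bis(2-phenylethyl)-4H,4'H-[5,5'-bichromene]-4,4'-dione | O=c1c(I)c(CCc2ccccc2)oc2ccc(OC)c(-c3ccc(OC)c4oc(CCc5ccccc5)c(I)c(=O)c34)c12
F2 | step 9 | 6,8'-dimethoxy-2,2'-bis(2-phenylethyl)-4H,4'H-[5,5'-bichromene]-4,4'-dione | O=c1cc(CCc2ccccc2)oc2ccc(OC)c(-c3ccc(OC)c4oc(CCc5ccccc5)cc(=O)c34)c12
F3 | step 6 | 3,3',4',6-tetramethoxy-[1,1'-biphenyl]-2,2'-dicarboxylic acid | COc1ccc(OC)c(-c2ccc(OC)c(OC)c2C(=O)O)c1C(=O)O
F4 | step 6 | 3,3',4',6-tetramethoxy-[1,1'-biphenyl]-2,2'-dicarbonyl dichloride | COc1ccc(OC)c(-c2ccc(OC)c(OC)c2C(Cl)=O)c1C(Cl)=O
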